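The data come from a simulation from invented constants.

At late times target is falling: at 12.0 d red, green and teal hold 0.4%, 0.3% and 1.4%, each below its first reading .

| flask | starting material | reagent | second substrate | remark | time |
|---|---|---|---|---|---|
| red | 0.20 M | 0.80 M | 0.40 M | run made earlier |  |
| green | 0.80 M | 0.80 M | 0.40 M | run made earlier |  |
| teal | 0.40 M | 0.80 M | 0.20 M | run made earlier |  |
| flask | 0.40 M | 0.800 M | 0.400 M |  | 15 d |

| run | time / d | target / % |
|---|---|---|
| red | 0.125 | 14.0 |
| red | 0.500 | 15.7 |
| red | 2.50 | 8.2 |
| red | 12.0 | 0.4 |
| green | 0.125 | 7.0 |
| green | 0.500 | 4.3 |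
| green | 2.50 | 1.3 |
| green | 12.0 | 0.3 |
| teal | 0.125 | 13.0 |
| teal | 0.500 | 12.0 |
| teal | 2.50 | 5.0 |
| teal | 12.0 | 1.4 |

(readings scatter by 0.5 percentage points)



- time up to 15 d at which target stands highest
- the amount of target, in percent of the starting material charged, at that time

I turn the question round: for the flask to peak at the end of the allowed time, target would have to stand as high there as early on. I test that in powers of ten (lg) on teal, which has the flask's charges of starting material and reagent. I take teal's tail slope s, then extend its fall from the first reading to the longest time allowed:

s = lg(5.0 / 1.4) / (12.0 d − 2.50 d) = 0.0582 d⁻¹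

drop = lg(13.0 / 1.4) + s × (15 d − 12.0 d) = 1.14

This tail drop, the lg of the highest level over the level at the end, would have to be zero for a late peak. My estimate, taken from teal's readings, stands 1.14 above zero, so I commit to an early peak for the flask. Its height then has to come from the early readings, and that cheap route is the forecast's: it gives 0.2 d and 12.5%, on the ground that the flask “sits between red and green and close to teal”.

The flask peaks at 0.197 d with 11.4% and holds 0.800% at 15.0 d, a drop of 1.15 against my 1.14.

starting material + target → side product (k = 0.0130 M⁻¹ min⁻¹); reagent + target → over-reaction product (k = 0.00230 M⁻¹ min⁻¹); starting material + reagent → target (k = 0.00240 M⁻¹ min⁻¹); starting material + second substrate → cross product (k = 0.00400 M⁻¹ min⁻¹); 2 reagent → homo dimer (k = 4.90 × 10⁻⁴ M⁻¹ min⁻¹); second substrate + reagent → second product (k = 0.0200 M⁻¹ min⁻¹) At 0.0319 d target, the intermediate of these consecutive reactions, has a half-life of 0.11 d by its reaction with starting material to side product, shorter than the 0.35 d half-life of starting material by the step that forms target. That half-life of target is also shorter than the 15 d allowed. The neighbour flask with 2.0 M of reagent reaches 22.5% and ends at 0.128%, a drop of 2.25.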